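**Remarks before the route**

- Atom numbers are those of benzofuran (O1, C2, C3, C3a, C4 to C7, C7a). Ring A is the benzo ring and ring B the 2,4-dihydroxyphenyl ring (C1' to C6'). The target is taken as the open hydroxy aldehyde, not as the cyclic hemiacetal that the 2'-hydroxyl could form with the formyl group.
- The skeletons of 15 and 16 were checked atom by atom against 18. The acetal oxygen sits on the ring A carbon next to the only aromatic C–H, so it becomes O1 and the side chain falls at C5. No correction of connectivity is needed.
- Four design choices differ from the most direct layout and are justified where they occur: acetal before iodination, side-chain coupling before phenol silylation, a triethylsilyl group on the tertiary oxygen, and a zinc acetylide coupling in the same flask as the alkyne formation.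

## Structural features

The target is a 2-arylbenzofuran. Ring A is fused to a furan (O1, C2, C3); C2 carries ring B through the C2–C1' bond and C3 carries a formyl group. Ring A is substituted everywhere except C7: O1 on C7a, a free hydroxyl on C4, the 3-hydroxy-3-methylbutyl chain on C5 and a methoxy group on C6. There is no stereocentre, so no neighbouring stereocentres have to be related; every problem is one of regiochemistry and of functional-group tolerance.

The fragile elements are three:
- the electron-rich polyphenol, which is easily oxidised;
- the aldehyde, flanked by the C4 hydroxyl and the 2'-hydroxyl;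
- the tertiary alcohol, which in acid can lose water or close onto the C4 hydroxyl to give a 2,2-dimethylchroman.

The real difficulty is threefold. The two ring A oxygens ortho to C3a must be told apart (one becomes O1, the other the C4 hydroxyl). The side chain must sit at C5 and not at C7. The one-carbon unit must enter at C3 and not at the equally electron-rich C7.

The key step exploits the fact that C3 is bonded to C2, the carbon that O1 attacks when the furan closes. An acetal on the future O1 therefore releases its CH2OMe unit one atom away from the carbon–metal bond that forms at C3 during the O1–C2 closure.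

## Logic of the disconnections

**18 to 17.** Only four O–Si bonds are cut (C4–O, 2'–O, 4'–O and the side-chain oxygen). The free triphenol aldehyde is sensitive to air and acid, so it appears only at the end. All four masks are silyl groups, so one fluoride treatment suffices and neither acid (tertiary alcohol) nor hydrogenolysis (aldehyde) is needed. The demand is that all four ethers cleave under one mild set of conditions; this is why the side-chain oxygen carries the more labile triethylsilyl group rather than a bulkier one.

**17 to 16.** No skeletal bond is cut. The formyl C=O is traced back to the two C–H bonds of a CH2–OMe group on C3. The gain is that no electrophilic formylation is needed, which could not be trusted to choose C3 over C7. The demand is an oxidation that picks out this one methylene; it is the only one whose cation is conjugated through C2 to O1 and ring B. It must also come before the phenols are set free.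

**16 to 15 (key).** The bonds O1–C2 and C3–CH2 are cut. The furan ring and the C3 carbon are both removed, and what remains is a diaryl alkyne whose ring A oxygen carries the one-carbon unit as part of an acetal. The demand is that exactly one of the three oxygens ortho to the alkyne reacts. That oxygen alone is an acetal oxygen and lies next to the ring A C–H; the other two carry bulky silyl groups.

**15 to 10 and 12.** The sp–sp2 bond between the alkyne and ring B (the future C2–C1' bond) is cut, which splits the molecule into two aromatic halves. The demand is a coupling of two crowded, electron-rich partners without dimerisation of the alkyne. The acetylide is therefore generated from 10 and used as its zinc derivative (13, then 14) in the same flask.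

**10 to 9.** The C=C bond between the future C3 and the future C2 is cut. C2 then comes from a one-carbon reagent and ring A is reduced to a benzaldehyde. The demand is an olefination of a di-ortho-substituted aldehyde under conditions that spare an aryl acetal and two silyl ethers.

**9 to 8.** The O–Si bond at the future C4 oxygen is cut. An aryl silyl ether ortho to a formyl group is labile to base, so it is introduced only after the aqueous-base coupling and one step before the aldehyde is consumed. The demand is silylation of a hindered, hydrogen-bonded phenol.

**8 to 4 and 6 (through 7).** The sp2–sp3 bond C5–CH2 is cut. The whole side chain then comes from 5 in one coupling and the iodine of 4 marks the position. The demand is a coupling that tolerates a free phenol and an aldehyde, with no B–H left when the aldehyde is added.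

**4 to 3, 3 to 2, 2 to 1.** The C–I bond, then the O–CH2 bond of the acetal, then the O–CH3 bond are cut. The order matters. In 2 the two phenols are equivalent, so the acetal can go on only one kind of oxygen. In 3 the one remaining free phenol directs the iodine to its own ortho position. One step thus settles which oxygen becomes O1 and where the side chain goes. The demands are para-selective methylation of 1 and ortho-selective iodination of 3.

**6 to 5 and 12 to 11.** Only O–Si bonds are cut. Both are single protections of commercial materials and lie off the longest sequence.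

## Other disconnections considered

**Alternative 1:** ring transposition of a 3-aroylbenzofuran-2-one.

- Cut and forward step: the O1–C2 bond of ester A2 is cut, leading back to the isomeric lactone A1. HCl in methanol would open the lactone of A1, one of the two equivalent ring A phenol oxygens would add to the ring B ketone, and loss of water would give the aromatic furan. The former lactone carbonyl is left as the C3 ester of A2.
- In favour: no metal is needed. Ring A is symmetric at that stage, so the closure has no regiochemical question. The C3 carbon arrives regiospecifically and at a stable oxidation level.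
- Against, here: A2 has neither the C5 side chain nor the C6 methyl ether. The C6 hydroxyl could probably be methylated selectively, since the C4 hydroxyl is hydrogen-bonded to the ester. The side chain would then have to enter at C5 by electrophilic substitution in competition with C7; both positions lie between two oxygens. The ester must be taken down to the aldehyde by reduction and re-oxidation. The benzyl ethers must be removed without harming the aldehyde or the tertiary alcohol.
- Comparison:
  - Structure: the chosen plan is stronger, because it fixes the ring A pattern before the furan exists, where a chelated phenol can direct.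
  - Mechanism: Alternative 1 is the better of the two. An acid-promoted condensation is simpler and less sensitive to crowding than a platinum cascade on an alkyne with three ortho substituents. It is the equal of the chosen plan in placing the C3 carbon without a formylation.
  - Step economy: A2 would be reached in fewer steps than 16, but about six further operations would follow, one of doubtful regiochemistry, against two in the chosen plan.

**Alternative 2:** Danheiser benzannulation.

- Cut and forward step: four bonds of ring A are cut at once (C7–C7a, C3a–C4, C4–C5, C6–C7), leaving furyl diazo ketone A3 and methoxyalkyne A4. Irradiation of A3 would trigger a Wolff rearrangement in which the furan migrates (C7–C7a). A [2+2] cycloaddition with A4 would join the ketene carbonyl carbon to the alkyl-bearing alkyne carbon (C4–C5 and C6–C7). On heating, a four-electron ring opening, a six-electron closure onto the furan C–H carbon next to the ester (C3a–C4) and tautomerisation would give phenol A5.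
- In favour: the mechanism places every substituent of ring A. No phenol differentiation and no halogenation regiochemistry is needed. The C4 hydroxyl emerges free and distinct from the C6 methyl ether, and the C3 carbon is present as an ester from the start. On the control of the ring A pattern this alternative is the better of the two.
- Against, here: A3 and A4 each need several steps. A diazo ketone must be handled and photolysed. The electrocyclic closure has to occur at a furan carbon flanked by the ester. After A5, the ester, which sits peri to a free hydroxyl, must still be reduced and re-oxidised to the aldehyde.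
- Comparison:
  - Mechanism: both plans rest on a cascade; a four-stage pericyclic sequence and a platinum isomerisation stand about equal in confidence.
  - Step economy: the key step forms four bonds against two, but the two fragments should cost more steps than 10 and 12, and three operations follow A5 against two after 16. The chosen plan should be shorter overall.

**Alternative 3:** coumestan by C–H oxidative closure.

- Cut and forward step: the O1–C7a bond of coumestan A7 is cut, leading back to 4-hydroxy-3-arylcoumarin A6. With Pd(OAc)2 and a stoichiometric oxidant, the enolic oxygen would bind divalent palladium, the only ortho C–H of ring A would be palladated, and C–O reductive elimination would close the furan. Zerovalent palladium would then be re-oxidised.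
- In favour: ring A needs only two oxygens before the key step, since O1 is supplied by the coumarin. Its ring A building block is therefore simpler than 10, and on this point the alternative is the better. The single ortho C–H makes the closure unambiguous, which equals the chosen plan. The lactone protects the C3 carbon and the 2'-oxygen at once.
- Against, here: the closure is an oxidation, usually at high temperature, on a substrate that carries acetals and a free tertiary alcohol. The lactone of A7 must then be reduced only as far as the aldehyde level, with over-reduction as the obvious danger. The acetals must finally be removed with acid, which is the one condition the tertiary alcohol next to the C4 hydroxyl tolerates least.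
- Comparison:
  - Mechanism: the chosen plan is redox-neutral at the ring-forming step and ends under fluoride, which suits the fragile groups better.
  - Step economy: the two plans should be about equal in length up to the key step. The end-game of Alternative 3 is the riskier one.

Key step: step 10

## Route

Step 1
Reactants: 1 2,4,6-trihydroxybenzaldehyde
Product: 2 2,6-dihydroxy-4-methoxybenzaldehyde
Conditions: Me2SO4 (1.0 equiv), K2CO3 (1.0 equiv), acetone, 0 °C → rt
Reagents that add atoms: dimethyl sulfate, COS(=O)(=O)OC
Why: Williamson O-methylation; the 4-hydroxyl is the most acidic and the only one not tied to the formyl oxygen by a hydrogen bond, so with one equivalent each of base and electrophile it should react first.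

Step 2
Reactants: 2 2,6-dihydroxy-4-methoxybenzaldehyde
Product: 3 2-hydroxy-4-methoxy-6-(methoxymethoxy)benzaldehyde
Conditions: MOMCl (1.05 equiv), i-Pr2NEt, CH2Cl2, 0 °C
Reagents that add atoms: chloromethyl methyl ether, COCCl
Why: O-alkylation to the mixed acetal; 2 is symmetric, so either phenol gives the same product, and the remaining hydroxyl is then held in a hydrogen bond to the formyl group, which slows a second alkylation.

Step 3
Reactants: 3 2-hydroxy-4-methoxy-6-(methoxymethoxy)benzaldehyde
Product: 4 2-hydroxy-3-iodo-4-methoxy-6-(methoxymethoxy)benzaldehyde
Conditions: BnMe3N+ ICl2− (1.05 equiv), NaHCO3, CH2Cl2/MeOH, rt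
Reagents that add atoms: benzyltrimethylammonium dichloroiodate, C[N+](C)(C)Cc1ccccc1.Cl[I-]Cl
Why: Electrophilic aromatic iodination; in 2-hydroxy-4,6-dialkoxybenzaldehydes the free, chelated phenol directs the halogen to its own ortho position, so iodine should enter at C3 next to the free hydroxyl and leave the acetal on the oxygen beside the remaining C–H; hydrogen carbonate keeps the medium non-acidic for the acetal.

Step 4
Reactants: 5 2-methylbut-3-en-2-ol
Product: 6 triethyl[(2-methylbut-3-en-2-yl)oxy]silane
Conditions: TESOTf, 2,6-lutidine, CH2Cl2, 0 °C
Reagents that add atoms: triethylsilyl trifluoromethanesulfonate, CC[Si](CC)(CC)OS(=O)(=O)C(F)(F)F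
Why: Silylation of a tertiary alcohol with a silyl triflate and a hindered base, since a chlorosilane would be slow at this oxygen; the triethylsilyl group is chosen so that it falls later under the same mild fluoride as the aryl silyl ethers.

Step 5
Reactants: 6 triethyl[(2-methylbut-3-en-2-yl)oxy]silane; 4 2-hydroxy-3-iodo-4-methoxy-6-(methoxymethoxy)benzaldehyde
Product: 8 2-hydroxy-4-methoxy-6-(methoxymethoxy)-3-[3-methyl-3-(triethylsilyloxy)butyl]benzaldehyde, via B-alkyl-9-BBN adduct 7 (not isolated)
Conditions: 6 (1.6 equiv), 9-BBN (1.5 equiv), THF, 0 °C → rt; then 4, Pd(dppf)Cl2 (5 mol %), aq. K3PO4, THF/DMF, 50 °C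
Reagents that add atoms: none
Why: Anti-Markovnikov hydroboration puts boron on the terminal carbon and the B-alkyl Suzuki–Miyaura coupling joins this primary alkyl group to the aryl iodide; the phenol is left free so that no aryl silyl ether ortho to a formyl group meets aqueous base, and the alkene is in excess over the borane so that no B–H remains to reduce the aldehyde.

Step 6
Reactants: 8 2-hydroxy-4-methoxy-6-(methoxymethoxy)-3-[3-methyl-3-(triethylsilyloxy)butyl]benzaldehyde
Product: 9 2-(tert-butyldimethylsilyloxy)-4-methoxy-6-(methoxymethoxy)-3-[3-methyl-3-(triethylsilyloxy)butyl]benzaldehyde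
Conditions: TBSOTf, 2,6-lutidine, CH2Cl2, −78 → 0 °C
Reagents that add atoms: tert-butyldimethylsilyl trifluoromethanesulfonate, CC(C)(C)[Si](C)(C)OS(=O)(=O)C(F)(F)F
Why: O-silylation of a hindered, hydrogen-bonded phenol calls for the reactive silyl triflate; at low temperature with a hindered base the aryl acetal, the aldehyde and the tertiary silyl ether should be untouched.

Step 7
Reactants: 9 2-(tert-butyldimethylsilyloxy)-4-methoxy-6-(methoxymethoxy)-3-[3-methyl-3-(triethylsilyloxy)butyl]benzaldehyde
Product: 10 2-(tert-butyldimethylsilyloxy)-1-(2,2-dibromoethenyl)-4-methoxy-6-(methoxymethoxy)-3-[3-methyl-3-(triethylsilyloxy)butyl]benzene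
Conditions: CBr4 (2 equiv), PPh3 (4 equiv), Et3N, CH2Cl2, 0 °C
Reagents that add atoms: carbon tetrabromide, BrC(Br)(Br)Br
Why: Ramirez dibromo-olefination, the first stage of the Corey–Fuchs sequence: the ylide from PPh3 and CBr4 converts the aldehyde into the 1,1-dibromoalkene; triethylamine buffers traces of HBr for the acetal and the silyl ethers, and the zinc variant is avoided because ZnBr2 would threaten the acetal.

Step 8
Reactants: 11 4-iodoresorcinol
Product: 12 1-iodo-2,4-bis(triisopropylsilyloxy)benzene
Conditions: TIPSCl (2.4 equiv), imidazole, DMF, rt → 40 °C
Reagents that add atoms: triisopropylsilyl chloride, CC(C)[Si](Cl)(C(C)C)C(C)C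
Why: Standard silylation of both phenols; the bulky triisopropylsilyl groups are chosen so that the ring B 2'-oxygen cannot later compete as a nucleophile at the alkyne.

Step 9
Reactants: 10 2-(tert-butyldimethylsilyloxy)-1-(2,2-dibromoethenyl)-4-methoxy-6-(methoxymethoxy)-3-[3-methyl-3-(triethylsilyloxy)butyl]benzene; 12 1-iodo-2,4-bis(triisopropylsilyloxy)benzene
Product: 15 1-{[2,4-bis(triisopropylsilyloxy)phenyl]ethynyl}-2-(tert-butyldimethylsilyloxy)-4-methoxy-6-(methoxymethoxy)-3-[3-methyl-3-(triethylsilyloxy)butyl]benzene, via lithium acetylide 13 (not isolated), via alkynylzinc chloride 14 (not isolated)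
Conditions: n-BuLi (2.1 equiv), THF, −78 → 0 °C; ZnCl2 (1.2 equiv), THF, −78 °C → rt; then 12, Pd(PPh3)4 (5 mol %), THF, 50 °C
Reagents that add atoms: none
Why: The second stage of the Corey–Fuchs sequence (bromine–lithium exchange, Fritsch–Buttenberg–Wiechell shift, deprotonation) gives the lithium acetylide, which is transmetalated to zinc and joined to the aryl iodide by Negishi coupling at zerovalent palladium; no copper and no free terminal alkyne are present, so oxidative dimerisation of the electron-rich alkyne is avoided and one isolation is saved.

Step 10
Reactants: 15 1-{[2,4-bis(triisopropylsilyloxy)phenyl]ethynyl}-2-(tert-butyldimethylsilyloxy)-4-methoxy-6-(methoxymethoxy)-3-[3-methyl-3-(triethylsilyloxy)butyl]benzene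
Product: 16 2-[2,4-bis(triisopropylsilyloxy)phenyl]-4-(tert-butyldimethylsilyloxy)-6-methoxy-3-(methoxymethyl)-5-[3-methyl-3-(triethylsilyloxy)butyl]benzofuran
Conditions: PtCl2 (5 mol %), 1,5-cyclooctadiene (20 mol %), toluene, 30 → 60 °C
Reagents that add atoms: none
Why: This is an alkyne carboalkoxylation with 1,3-shift, the known platinum-catalysed isomerisation of ortho-alkynylphenyl acetals to 2,3-disubstituted benzofurans. PtCl2, kept in solution by the diene, binds the diaryl alkyne as a π-acid, and the acetal oxygen adds anti to the metal at the alkyne carbon that carries ring B, which closes the furan in a 5-endo-dig mode and gives a 3-platinated benzofuran oxonium ion. The oxonium ion sheds the methoxymethyl cation, an oxocarbenium ion, and the carbon–platinum bond at C3 captures it, which forms C3–CH2OMe and returns divalent platinum, so nothing is consumed. One ring (the furan) and two bonds (O1–C2 and C3–CH2) are formed and no stereocentre arises. The step needs chemoselectivity among three oxygens ortho to the alkyne: only the acetal oxygen can release a stabilised cation, whereas the C4 and 2' oxygens carry bulky silyl groups that should neither cyclise nor migrate. It also needs the one-carbon unit at C3 and not at C7, which the mechanism secures because the cation is set free next to the C3–Pt bond. The acetal oxygen sits on the ring A carbon beside the only aromatic C–H of that ring, so the side chain ends up at C5 between the C4 oxygen and the C6 methoxy group.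

Step 11
Reactants: 16 2-[2,4-bis(triisopropylsilyloxy)phenyl]-4-(tert-butyldimethylsilyloxy)-6-methoxy-3-(methoxymethyl)-5-[3-methyl-3-(triethylsilyloxy)butyl]benzofuran
Product: 17 2-[2,4-bis(triisopropylsilyloxy)phenyl]-4-(tert-butyldimethylsilyloxy)-6-methoxy-5-[3-methyl-3-(triethylsilyloxy)butyl]benzofuran-3-carbaldehyde
Conditions: DDQ (2 equiv), CH2Cl2/pH 7 buffer (10:1), 0 °C → rt
Reagents that add atoms: water, O
Why: Oxidation of an electron-rich benzylic methyl ether by DDQ: hydride abstraction from C3–CH2 gives an oxocarbenium ion stabilised through C2 by O1 and ring B, water adds, and the hemiacetal loses methanol to give the aldehyde; all phenols are still silylated, so the quinone finds no free phenol to oxidise.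

Step 12
Reactants: 17 2-[2,4-bis(triisopropylsilyloxy)phenyl]-4-(tert-butyldimethylsilyloxy)-6-methoxy-5-[3-methyl-3-(triethylsilyloxy)butyl]benzofuran-3-carbaldehyde
Product: 18 2-(2,4-dihydroxyphenyl)-4-hydroxy-5-(3-hydroxy-3-methylbutyl)-6-methoxybenzofuran-3-carbaldehyde
Conditions: TBAF (6 equiv), AcOH (6 equiv), THF, 0 °C → rt
Reagents that add atoms: none
Why: Fluoride-induced cleavage of all four O–Si bonds; the three aryl silyl ethers and the tertiary triethylsilyl ether should fall under the same mild treatment, acetic acid tempers the basicity of the phenoxides, and the absence of strong acid protects the tertiary alcohol from dehydration or closure onto the C4 hydroxyl.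

## Compound list

1 | 2,4,6-trihydroxybenzaldehyde | O=Cc1c(O)cc(O)cc1O | starting material
2 | 2,6-dihydroxy-4-methoxybenzaldehyde | COc1cc(O)c(C=O)c(O)c1 | intermediate
3 | 2-hydroxy-4-methoxy-6-(methoxymethoxy)benzaldehyde | COCOc1cc(OC)cc(O)c1C=O | intermediate
4 | 2-hydroxy-3-iodo-4-methoxy-6-(methoxymethoxy)benzaldehyde | COCOc1cc(OC)c(I)c(O)c1C=O | intermediate
5 | 2-methylbut-3-en-2-ol | C=CC(C)(C)O | starting material
6 | triethyl[(2-methylbut-3-en-2-yl)oxy]silane | C=CC(C)(C)O[Si](CC)(CC)CC | intermediate
7 | 9-[3-methyl-3-(triethylsilyloxy)butyl]-9-borabicyclo[3.3.1]nonane | CC[Si](CC)(CC)OC(C)(C)CCB1C2CCCC1CCC2 | intermediate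
8 | 2-hydroxy-4-methoxy-6-(methoxymethoxy)-3-[3-methyl-3-(triethylsilyloxy)butyl]benzaldehyde | COCOc1cc(OC)c(CCC(C)(C)O[Si](CC)(CC)CC)c(O)c1C=O | intermediate
9 | 2-(tert-butyldimethylsilyloxy)-4-methoxy-6-(methoxymethoxy)-3-[3-methyl-3-(triethylsilyloxy)butyl]benzaldehyde | COCOc1cc(OC)c(CCC(C)(C)O[Si](CC)(CC)CC)c(O[Si](C)(C)C(C)(C)C)c1C=O | intermediate
10 | 2-(tert-butyldimethylsilyloxy)-1-(2,2-dibromoethenyl)-4-methoxy-6-(methoxymethoxy)-3-[3-methyl-3-(triethylsilyloxy)butyl]benzene | COCOc1cc(OC)c(CCC(C)(C)O[Si](CC)(CC)CC)c(O[Si](C)(C)C(C)(C)C)c1C=C(Br)Br | intermediate
11 | 4-iodoresorcinol | Oc1ccc(I)c(O)c1 | starting material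
12 | 1-iodo-2,4-bis(triisopropylsilyloxy)benzene | CC(C)[Si](Oc1ccc(I)c(O[Si](C(C)C)(C(C)C)C(C)C)c1)(C(C)C)C(C)C | intermediate
13 | lithium acetylide of ring A, {2-(tert-butyldimethylsilyloxy)-4-methoxy-6-(methoxymethoxy)-3-[3-methyl-3-(triethylsilyloxy)butyl]phenyl}ethynyllithium | COCOc1cc(OC)c(CCC(C)(C)O[Si](CC)(CC)CC)c(O[Si](C)(C)C(C)(C)C)c1C#C[Li] | intermediate
14 | alkynylzinc chloride of ring A, chloro({2-(tert-butyldimethylsilyloxy)-4-methoxy-6-(methoxymethoxy)-3-[3-methyl-3-(triethylsilyloxy)butyl]phenyl}ethynyl)zinc | COCOc1cc(OC)c(CCC(C)(C)O[Si](CC)(CC)CC)c(O[Si](C)(C)C(C)(C)C)c1C#C[Zn]Cl | intermediate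
15 | 1-{[2,4-bis(triisopropylsilyloxy)phenyl]ethynyl}-2-(tert-butyldimethylsilyloxy)-4-methoxy-6-(methoxymethoxy)-3-[3-methyl-3-(triethylsilyloxy)butyl]benzene | COCOc1cc(OC)c(CCC(C)(C)O[Si](CC)(CC)CC)c(O[Si](C)(C)C(C)(C)C)c1C#Cc1ccc(O[Si](C(C)C)(C(C)C)C(C)C)cc1O[Si](C(C)C)(C(C)C)C(C)C | intermediate
16 | 2-[2,4-bis(triisopropylsilyloxy)phenyl]-4-(tert-butyldimethylsilyloxy)-6-methoxy-3-(methoxymethyl)-5-[3-methyl-3-(triethylsilyloxy)butyl]benzofuran | COCc1c(-c2ccc(O[Si](C(C)C)(C(C)C)C(C)C)cc2O[Si](C(C)C)(C(C)C)C(C)C)oc2cc(OC)c(CCC(C)(C)O[Si](CC)(CC)CC)c(O[Si](C)(C)C(C)(C)C)c12 | intermediate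
17 | 2-[2,4-bis(triisopropylsilyloxy)phenyl]-4-(tert-butyldimethylsilyloxy)-6-methoxy-5-[3-methyl-3-(triethylsilyloxy)butyl]benzofuran-3-carbaldehyde | O=Cc1c(-c2ccc(O[Si](C(C)C)(C(C)C)C(C)C)cc2O[Si](C(C)C)(C(C)C)C(C)C)oc2cc(OC)c(CCC(C)(C)O[Si](CC)(CC)CC)c(O[Si](C)(C)C(C)(C)C)c12 | intermediate
18 | 2-(2,4-dihydroxyphenyl)-4-hydroxy-5-(3-hydroxy-3-methylbutyl)-6-methoxybenzofuran-3-carbaldehyde | COc1cc2oc(-c3ccc(O)cc3O)c(C=O)c2c(O)c1CCC(C)(C)O | target

## Step count and least certain steps

Total step count: 12. Longest linear sequence: 10 steps (steps 1, 2, 3, 5, 6, 7, 9, 10, 11, 12, from 1 to 18). Steps 4 and 8 are single protections that feed in from the side.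

**Step 10 (key step).**
- What may go wrong: the alkyne is flanked by three ortho substituents, so π-activation may be slow. Protonolysis of the carbon–platinum bond may overtake recapture of the methoxymethyl cation, which would close the furan without transfer of the carbon unit. The cation may also be delivered between molecules to the electron-rich C7.
- Fallback: this sets out from 15 and comes back at 17, so it also bypasses step 11. Iodocyclisation of 15 with I2 and NaHCO3 in CH2Cl2 is the known electrophilic cyclisation of ortho-alkynylphenyl ethers, in which the acetal oxygen attacks the iodonium ion and loses its alkyl group. It would give 2-[2,4-bis(triisopropylsilyloxy)phenyl]-4-(tert-butyldimethylsilyloxy)-3-iodo-6-methoxy-5-[3-methyl-3-(triethylsilyloxy)butyl]benzofuran F1. Iodine–magnesium exchange with i-PrMgCl·LiCl in THF at −40 °C and quenching with DMF would then give 17.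

**Step 11.**
- What may go wrong: electron transfer from the very electron-rich aryl rings to the quinone may cause over-oxidation. Hydride abstraction may be slow if the crowded C3 substituent cannot align with the π-system. Silyl groups may be lost in the wet medium.
- Fallback: this sets out from 16 and comes back at 17 and replaces C–H oxidation by C–O ionisation. Me2BBr in CH2Cl2 at −78 °C should cleave the doubly activated benzylic methyl ether to 3-(bromomethyl)-2-[2,4-bis(triisopropylsilyloxy)phenyl]-4-(tert-butyldimethylsilyloxy)-6-methoxy-5-[3-methyl-3-(triethylsilyloxy)butyl]benzofuran F2. Without isolation, N-methylmorpholine N-oxide in MeCN would displace bromide and eliminate to give 17 (Kornblum-type oxidation of a benzylic halide).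

**Step 5.**
- What may go wrong: oxidative addition to the electron-rich, di-ortho-substituted iodide is slowed further when the phenol is present as its phenoxide. This leaves room for protodeiodination and for β-hydride loss from the alkylpalladium intermediate. The phenoxide may also tie up the borane.
- Fallback: this sets out from 4 and comes back at 9.
  1. TBSOTf and 2,6-lutidine would give 2-(tert-butyldimethylsilyloxy)-3-iodo-4-methoxy-6-(methoxymethoxy)benzaldehyde F3.
  2. Sonogashira coupling with 2-methylbut-3-yn-2-ol (Pd(PPh3)2Cl2, CuI, Et3N, rt, no water) would give 2-(tert-butyldimethylsilyloxy)-3-(3-hydroxy-3-methylbut-1-yn-1-yl)-4-methoxy-6-(methoxymethoxy)benzaldehyde F4.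
  3. Hydrogenation (H2, Pd/C, EtOAc) would saturate the alkyne to 2-(tert-butyldimethylsilyloxy)-3-(3-hydroxy-3-methylbutyl)-4-methoxy-6-(methoxymethoxy)benzaldehyde F5.
  4. TESOTf and 2,6-lutidine would give 9.

**Step 9.**
- What may go wrong: transmetalation to zinc may be incomplete, or the coupling of two hindered partners may be slow, so that the acetylide is merely protonated on work-up. The three operations in one flask also make it hard to find which stage underperforms.
- Fallback: this sets out from 10 and comes back at 15. Treatment with n-BuLi and an aqueous NH4Cl quench would give 2-(tert-butyldimethylsilyloxy)-1-ethynyl-4-methoxy-6-(methoxymethoxy)-3-[3-methyl-3-(triethylsilyloxy)butyl]benzene F6, which can be purified. A Sonogashira coupling with 12 (Pd(PPh3)2Cl2, CuI, Et3N/THF, degassed, 50 °C) would then give 15.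

**Step 3.**
- What may go wrong: regioselectivity may be poor, with iodination para to the free phenol (between the acetal oxygen and the methoxy group). That would later exchange the roles of the two ring A oxygens and place the side chain at C7. Loss of the acetal in the halogenating medium is a lesser risk.
- Fallback: this sets out from 2 and comes back at 4. The symmetric diol 2 is iodinated first under the same conditions; it has only one kind of free position, so it would give 2,6-dihydroxy-3-iodo-4-methoxybenzaldehyde F7. MOMCl (1 equiv) and i-Pr2NEt should then alkylate the less hindered hydroxyl, the one remote from iodine, to give 4.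

**Step 1.**
- What may go wrong: selectivity rests only on a difference in acidity and hydrogen bonding, so over-alkylation at the ortho hydroxyls or incomplete conversion may leave a mixture.
- Fallback: this sets out from 1 and comes back at 2. Exhaustive methylation (excess Me2SO4, K2CO3, acetone, reflux) would give 2,4,6-trimethoxybenzaldehyde F8. AlCl3 in CH2Cl2 would then cleave only the two methoxy groups ortho to the formyl group, through chelation to the carbonyl oxygen, to give 2.

## Further compounds

F1 | step 10 | 2-[2,4-bis(triisopropylsilyloxy)phenyl]-4-(tert-butyldimethylsilyloxy)-3-iodo-6-methoxy-5-[3-methyl-3-(triethylsilyloxy)butyl]benzofuran | Ic1c(-c2ccc(O[Si](C(C)C)(C(C)C)C(C)C)cc2O[Si](C(C)C)(C(C)C)C(C)C)oc2cc(OC)c(CCC(C)(C)O[Si](CC)(CC)CC)c(O[Si](C)(C)C(C)(C)C)c12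
F2 | step 11 | 3-(bromomethyl)-2-[2,4-bis(triisopropylsilyloxy)phenyl]-4-(tert-butyldimethylsilyloxy)-6-methoxy-5-[3-methyl-3-(triethylsilyloxy)butyl]benzofuran | BrCc1c(-c2ccc(O[Si](C(C)C)(C(C)C)C(C)C)cc2O[Si](C(C)C)(C(C)C)C(C)C)oc2cc(OC)c(CCC(C)(C)O[Si](CC)(CC)CC)c(O[Si](C)(C)C(C)(C)C)c12
F3 | step 5 | 2-(tert-butyldimethylsilyloxy)-3-iodo-4-methoxy-6-(methoxymethoxy)benzaldehyde | COCOc1cc(OC)c(I)c(O[Si](C)(C)C(C)(C)C)c1C=O
F4 | step 5 | 2-(tert-butyldimethylsilyloxy)-3-(3-hydroxy-3-methylbut-1-yn-1-yl)-4-methoxy-6-(methoxymethoxy)benzaldehyde | COCOc1cc(OC)c(C#CC(C)(C)O)c(O[Si](C)(C)C(C)(C)C)c1C=O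
F5 | step 5 | 2-(tert-butyldimethylsilyloxy)-3-(3-hydroxy-3-methylbutyl)-4-methoxy-6-(methoxymethoxy)benzaldehyde | COCOc1cc(OC)c(CCC(C)(C)O)c(O[Si](C)(C)C(C)(C)C)c1C=O
F6 | step 9 | 2-(tert-butyldimethylsilyloxy)-1-ethynyl-4-methoxy-6-(methoxymethoxy)-3-[3-methyl-3-(triethylsilyloxy)butyl]benzene | COCOc1cc(OC)c(CCC(C)(C)O[Si](CC)(CC)CC)c(O[Si](C)(C)C(C)(C)C)c1C#C
F7 | step 3 | 2,6-dihydroxy-3-iodo-4-methoxybenzaldehyde | COc1cc(O)c(C=O)c(O)c1I
F8 | step 1 | 2,4,6-trimethoxybenzaldehyde | COc1cc(OC)c(C=O)c(OC)c1
A1 | alternative 1 | 3-[2,4-bis(benzyloxy)benzoyl]-4,6-dihydroxybenzofuran-2(3H)-one | O=C1Oc2cc(O)cc(O)c2C1C(=O)c1ccc(OCc2ccccc2)cc1OCc1ccccc1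
A2 | alternative 1 | methyl 2-[2,4-bis(benzyloxy)phenyl]-4,6-dihydroxybenzofuran-3-carboxylate | COC(=O)c1c(-c2ccc(OCc3ccccc3)cc2OCc2ccccc2)oc2cc(O)cc(O)c12
A3 | alternative 2 | methyl 2-[2,4-bis(tert-butyldimethylsilyloxy)phenyl]-5-(2-diazoacetyl)furan-3-carboxylate | COC(=O)c1cc(C(=O)C=[N+]=[N-])oc1-c1ccc(O[Si](C)(C)C(C)(C)C)cc1O[Si](C)(C)C(C)(C)C
A4 | alternative 2 | triethyl[(6-methoxy-2-methylhex-5-yn-2-yl)oxy]silane | COC#CCCC(C)(C)O[Si](CC)(CC)CC
A5 | alternative 2 | methyl 2-[2,4-bis(tert-butyldimethylsilyloxy)phenyl]-4-hydroxy-6-methoxy-5-[3-methyl-3-(triethylsilyloxy)butyl]benzofuran-3-carboxylate | COC(=O)c1c(-c2ccc(O[Si](C)(C)C(C)(C)C)cc2O[Si](C)(C)C(C)(C)C)oc2cc(OC)c(CCC(C)(C)O[Si](CC)(CC)CC)c(O)c12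
A6 | alternative 3 | 4-hydroxy-3-[3-(3-hydroxy-3-methylbutyl)-4-methoxy-2-(methoxymethoxy)phenyl]-7-(methoxymethoxy)-2H-chromen-2-one | O=c1oc2cc(OCOC)ccc2c(O)c1-c1ccc(OC)c(CCC(C)(C)O)c1OCOC
A7 | alternative 3 | 8-(3-hydroxy-3-methylbutyl)-9-methoxy-3,7-bis(methoxymethoxy)-6H-benzofuro[3,2-c]chromen-6-one | O=c1oc2cc(OCOC)ccc2c2oc3cc(OC)c(CCC(C)(C)O)c(OCOC)c3c12
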